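**Retrosynthetic overview**

1. Target 24 ← 23 (desilylation) ← 22 (selective aryl-ester aminolysis) ← 20 (double acylation); the C9' ester is put on last.
2. Key disconnection: the O1–C2 bond of the oxolane (O1; C2 bearing ring B; C3 bearing the C9' CH2O arm; C4 bearing the C7 benzylic CH2 of ring A; C5). C2 is para to the free hydroxyl of ring B, so the C2 methylene of seco diol 18 can be oxidised to a para-quinone methide carbon and captured by the C5 hydroxyl.
3. 18 ← 17 ← trans-dibenzyl lactone 16 (hydrogenolysis, hydride reduction); C3 and C4 are the (R,R) core of a dibenzylbutanediol whose two phenols already differ (silyl on ring A, benzyl on ring B).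
4. 16 ← lactone 12 + benzylic bromide 14 (trans alkylation, sets C3); 12 ← imide 7 + tert-butyl bromoacetate (Evans alkylation, sets C4) ← dihydroferulic acid 1.
5. Ring order: a temporary butyrolactone (step 4, opened in step 7), then the oxolane (step 9).

Key step: step 9

Remark on the chemistry: the two phenols are given different protecting groups (triisopropylsilyl on ring A, benzyl on ring B) before the two arms are joined, because a silyl chloride cannot be relied on to single out one phenol of the symmetric tetraol beside two primary alcohols; compounds 5, 8 and 13 are taken as commercial.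

**Route**

Step 1
Reactants: 1 3-(4-hydroxy-3-methoxyphenyl)propanoic acid; 2 triisopropylsilyl chloride
Product: 4 3-[3-methoxy-4-(triisopropylsilyloxy)phenyl]propanoic acid, via silyl ester 3 (not isolated)
Conditions: iPr3SiCl (2.3 equiv), imidazole (5 equiv), DMF, rt; then AcOH–THF–H2O (3:1:1), rt
Reagents that add atoms: triisopropylsilyl chloride (2), CC(C)[Si](Cl)(C(C)C)C(C)C
Why: Imidazole-promoted O-silylation caps both the phenol and the acid, and the much more labile silyl ester is then hydrolysed by aqueous acetic acid while the hindered aryl silyl ether should stay.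

Step 2
Reactants: 4 3-[3-methoxy-4-(triisopropylsilyloxy)phenyl]propanoic acid; 5 (4S)-4-benzyl-1,3-oxazolidin-2-one
Product: 7 (4S)-4-benzyl-3-{3-[3-methoxy-4-(triisopropylsilyloxy)phenyl]propanoyl}-1,3-oxazolidin-2-one, via mixed pivalic anhydride 6 (not isolated)
Conditions: Me3CCOCl, Et3N, THF, −20 °C; then LiCl, 5, −20 °C → rt
Reagents that add atoms: (4S)-4-benzyl-1,3-oxazolidin-2-one (5), O=C1N[C@@H](Cc2ccccc2)CO1
Why: N-Acylation of the oxazolidinone through a mixed anhydride (LiCl/Et3N protocol); the hindered pivaloyl carbonyl steers attack to the arylpropanoyl carbonyl.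

Step 3
Reactants: 7 (4S)-4-benzyl-3-{3-[3-methoxy-4-(triisopropylsilyloxy)phenyl]propanoyl}-1,3-oxazolidin-2-one; 8 tert-butyl bromoacetate
Product: 10 tert-butyl (3R)-4-[(4S)-4-benzyl-2-oxo-1,3-oxazolidin-3-yl]-3-{[3-methoxy-4-(triisopropylsilyloxy)phenyl]methyl}-4-oxobutanoate, via sodium Z-enolate 9 (not isolated)
Conditions: NaN(SiMe3)2, THF, −78 °C; then 8, −78 → −40 °C
Reagents that add atoms: tert-butyl bromoacetate (8), CC(C)(C)OC(=O)CBr
Why: Evans asymmetric alkylation; the chelated sodium Z-enolate is alkylated on the face away from the benzyl group of the auxiliary, which should set the new centre (later C4 of the oxolane) as R.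

Step 4
Reactants: 10 tert-butyl (3R)-4-[(4S)-4-benzyl-2-oxo-1,3-oxazolidin-3-yl]-3-{[3-methoxy-4-(triisopropylsilyloxy)phenyl]methyl}-4-oxobutanoate
Product: 12 (4R)-4-{[3-methoxy-4-(triisopropylsilyloxy)phenyl]methyl}oxolan-2-one, via hydroxy ester 11 (not isolated)
Conditions: LiBH4, H2O (1 equiv), THF, 0 °C; work-up, then TsOH·H2O (cat.), toluene, 60 °C
Reagents that add atoms: none
Why: Reductive removal of the auxiliary by hydride attack at the exocyclic imide carbonyl (the tert-butyl ester is spared), then acid-catalysed lactonisation by intramolecular transesterification; the stereocentre is not touched.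

Step 5
Reactants: 13 [4-(benzyloxy)-3-methoxyphenyl]methanol
Product: 14 1-(benzyloxy)-4-(bromomethyl)-2-methoxybenzene
Conditions: PBr3 (0.4 equiv), Et2O, 0 °C
Reagents that add atoms: phosphorus tribromide, BrP(Br)Br
Why: Bromination of a benzylic alcohol through its phosphite ester (SN2 by bromide); the aryl benzyl ether is inert under these conditions.

Step 6
Reactants: 12 (4R)-4-{[3-methoxy-4-(triisopropylsilyloxy)phenyl]methyl}oxolan-2-one; 14 1-(benzyloxy)-4-(bromomethyl)-2-methoxybenzene
Product: 16 (3R,4R)-3-{[4-(benzyloxy)-3-methoxyphenyl]methyl}-4-{[3-methoxy-4-(triisopropylsilyloxy)phenyl]methyl}oxolan-2-one, via lithium enolate 15 (not isolated)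
Conditions: LiN(SiMe3)2, THF, −78 °C; then 14, DMPU, −78 → −30 °C
Reagents that add atoms: none
Why: Lactone enolate alkylation with a benzylic bromide, which enters anti to the existing C4 substituent and should give the trans-2,3-dibenzylbutyrolactone with the new centre R.

Step 7
Reactants: 16 (3R,4R)-3-{[4-(benzyloxy)-3-methoxyphenyl]methyl}-4-{[3-methoxy-4-(triisopropylsilyloxy)phenyl]methyl}oxolan-2-one
Product: 17 (2R,3R)-2-{[4-(benzyloxy)-3-methoxyphenyl]methyl}-3-{[3-methoxy-4-(triisopropylsilyloxy)phenyl]methyl}butane-1,4-diol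
Conditions: LiAlH4, THF, 0 °C
Reagents that add atoms: none
Why: Hydride reduction of the lactone to the 1,4-diol; neither stereocentre is touched and the hindered aryl silyl ether should survive at 0 °C.

Step 8
Reactants: 17 (2R,3R)-2-{[4-(benzyloxy)-3-methoxyphenyl]methyl}-3-{[3-methoxy-4-(triisopropylsilyloxy)phenyl]methyl}butane-1,4-diol
Product: 18 (2R,3R)-2-[(4-hydroxy-3-methoxyphenyl)methyl]-3-{[3-methoxy-4-(triisopropylsilyloxy)phenyl]methyl}butane-1,4-diol, the mono(triisopropylsilyl) ether of (−)-secoisolariciresinol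
Conditions: H2 (1 atm), 10% Pd/C, EtOAc, rt
Reagents that add atoms: none
Why: Hydrogenolysis of the aryl benzyl ether frees the ring B phenol only; silyl ether and alcohols are inert.

Step 9
Reactants: 18 (2R,3R)-2-[(4-hydroxy-3-methoxyphenyl)methyl]-3-{[3-methoxy-4-(triisopropylsilyloxy)phenyl]methyl}butane-1,4-diol
Product: 20 [(2S,3R,4R)-2-(4-hydroxy-3-methoxyphenyl)-4-{[3-methoxy-4-(triisopropylsilyloxy)phenyl]methyl}oxolan-3-yl]methanol, via para-quinone methide 19 (not isolated)
Conditions: 2,3-dichloro-5,6-dicyano-1,4-benzoquinone (DDQ, 1.05 equiv), CH2Cl2, 0 °C; aq NaHCO3 work-up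
Reagents that add atoms: none
Why: DDQ forms a charge-transfer complex with the electron-rich free phenol of ring B and takes hydride from the benzylic C2–H para to that hydroxyl; loss of the phenolic proton gives para-quinone methide 19 and the hydroquinone. This is the known DDQ dehydrogenation of para-hydroxybenzyl groups to quinone methides with capture by an internal hydroxyl. The C5 hydroxyl adds to the exocyclic methide carbon in a 5-exo-trig oxa-conjugate addition that re-aromatises ring B and forms the O1–C2 bond of the oxolane; the C9' hydroxyl could only close a four-membered ring, and carbon attack by ring A would need a slower six-membered Friedel–Crafts closure. The new centre C2 is controlled by C3: the quinonoid ring sits anti to the C3 hydroxymethyl arm in the envelope transition state, giving 2,3-trans (2S), and the weakly acidic hydroquinone lets any cis isomer equilibrate to this more stable arrangement. The step needs site selectivity between the two benzylic methylenes, which the silyl cap on ring A secures because a silyl aryl ether cannot give a neutral quinone methide and is oxidised far more slowly; it also has to stop after one oxidation, for which one equivalent of oxidant at 0 °C is used.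

Step 10
Reactants: 20 [(2S,3R,4R)-2-(4-hydroxy-3-methoxyphenyl)-4-{[3-methoxy-4-(triisopropylsilyloxy)phenyl]methyl}oxolan-3-yl]methanol; 21 3-methylbutanoyl chloride
Product: 22 {(2S,3R,4R)-2-[3-methoxy-4-(3-methylbutanoyloxy)phenyl]-4-{[3-methoxy-4-(triisopropylsilyloxy)phenyl]methyl}oxolan-3-yl}methyl 3-methylbutanoate
Conditions: 21 (2.5 equiv), pyridine, 4-dimethylaminopyridine (cat.), CH2Cl2, 0 °C → rt
Reagents that add atoms: 3-methylbutanoyl chloride (21), CC(C)CC(=O)Cl
Why: DMAP-catalysed O-acylation with an acyl chloride esterifies the primary alcohol and the phenol together, so the two hydroxyls need not be told apart at this point.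

Step 11
Reactants: 22 {(2S,3R,4R)-2-[3-methoxy-4-(3-methylbutanoyloxy)phenyl]-4-{[3-methoxy-4-(triisopropylsilyloxy)phenyl]methyl}oxolan-3-yl}methyl 3-methylbutanoate
Product: 23 [(2S,3R,4R)-2-(4-hydroxy-3-methoxyphenyl)-4-{[3-methoxy-4-(triisopropylsilyloxy)phenyl]methyl}oxolan-3-yl]methyl 3-methylbutanoate
Conditions: pyrrolidine (3 equiv), CH2Cl2, 0 °C
Reagents that add atoms: none
Why: Chemoselective aminolysis; the aryl ester, with a phenoxide leaving group, should react with the secondary amine far faster than the alkyl ester.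

Step 12
Reactants: 23 [(2S,3R,4R)-2-(4-hydroxy-3-methoxyphenyl)-4-{[3-methoxy-4-(triisopropylsilyloxy)phenyl]methyl}oxolan-3-yl]methyl 3-methylbutanoate
Product: 24 (+)-9'-isovaleroxylariciresinol, [(2S,3R,4R)-2-(4-hydroxy-3-methoxyphenyl)-4-[(4-hydroxy-3-methoxyphenyl)methyl]oxolan-3-yl]methyl 3-methylbutanoate
Conditions: Bu4NF, AcOH (1:1), THF, 0 °C
Reagents that add atoms: none
Why: Fluoride-induced cleavage of the aryl silyl ether; the acetic acid buffer protonates the phenoxide so that the alkyl ester and the oxolane should stay intact.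

**Compound list**

1 | 3-(4-hydroxy-3-methoxyphenyl)propanoic acid | COc1cc(CCC(=O)O)ccc1O | starting material
2 | triisopropylsilyl chloride | CC(C)[Si](Cl)(C(C)C)C(C)C | starting material
3 | triisopropylsilyl 3-[3-methoxy-4-(triisopropylsilyloxy)phenyl]propanoate | COc1cc(CCC(=O)O[Si](C(C)C)(C(C)C)C(C)C)ccc1O[Si](C(C)C)(C(C)C)C(C)C | intermediate
4 | 3-[3-methoxy-4-(triisopropylsilyloxy)phenyl]propanoic acid | COc1cc(CCC(=O)O)ccc1O[Si](C(C)C)(C(C)C)C(C)C | intermediate
5 | (4S)-4-benzyl-1,3-oxazolidin-2-one | O=C1N[C@@H](Cc2ccccc2)CO1 | starting material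
6 | mixed anhydride of acid 4 and pivalic acid | COc1cc(CCC(=O)OC(=O)C(C)(C)C)ccc1O[Si](C(C)C)(C(C)C)C(C)C | intermediate
7 | (4S)-4-benzyl-3-{3-[3-methoxy-4-(triisopropylsilyloxy)phenyl]propanoyl}-1,3-oxazolidin-2-one | COc1cc(CCC(=O)N2[C@@H](Cc3ccccc3)COC2=O)ccc1O[Si](C(C)C)(C(C)C)C(C)C | intermediate
8 | tert-butyl bromoacetate | CC(C)(C)OC(=O)CBr | starting material
9 | sodium (Z)-enolate of imide 7 | [Na+].[O-]/C(=C\Cc1ccc(O[Si](C(C)C)(C(C)C)C(C)C)c(OC)c1)N1[C@@H](Cc2ccccc2)COC1=O | intermediate
10 | tert-butyl (3R)-4-[(4S)-4-benzyl-2-oxo-1,3-oxazolidin-3-yl]-3-{[3-methoxy-4-(triisopropylsilyloxy)phenyl]methyl}-4-oxobutanoate | CC(C)(C)OC(=O)C[C@@H](Cc1ccc(O[Si](C(C)C)(C(C)C)C(C)C)c(OC)c1)C(=O)N1[C@@H](Cc2ccccc2)COC1=O | intermediate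
11 | tert-butyl (3R)-4-hydroxy-3-{[3-methoxy-4-(triisopropylsilyloxy)phenyl]methyl}butanoate | CC(C)(C)OC(=O)C[C@@H](Cc1ccc(O[Si](C(C)C)(C(C)C)C(C)C)c(OC)c1)CO | intermediate
12 | (4R)-4-{[3-methoxy-4-(triisopropylsilyloxy)phenyl]methyl}oxolan-2-one | O=C1C[C@@H](Cc2ccc(O[Si](C(C)C)(C(C)C)C(C)C)c(OC)c2)CO1 | intermediate
13 | [4-(benzyloxy)-3-methoxyphenyl]methanol | COc1cc(CO)ccc1OCc1ccccc1 | starting material
14 | 1-(benzyloxy)-4-(bromomethyl)-2-methoxybenzene | COc1cc(CBr)ccc1OCc1ccccc1 | intermediate
15 | lithium enolate of lactone 12 | [Li+].[O-]C1=C[C@@H](Cc2ccc(O[Si](C(C)C)(C(C)C)C(C)C)c(OC)c2)CO1 | intermediate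
16 | (3R,4R)-3-{[4-(benzyloxy)-3-methoxyphenyl]methyl}-4-{[3-methoxy-4-(triisopropylsilyloxy)phenyl]methyl}oxolan-2-one | O=C1[C@H](Cc2ccc(OCc3ccccc3)c(OC)c2)[C@@H](Cc2ccc(O[Si](C(C)C)(C(C)C)C(C)C)c(OC)c2)CO1 | intermediate
17 | (2R,3R)-2-{[4-(benzyloxy)-3-methoxyphenyl]methyl}-3-{[3-methoxy-4-(triisopropylsilyloxy)phenyl]methyl}butane-1,4-diol | OC[C@H](Cc1ccc(OCc2ccccc2)c(OC)c1)[C@@H](Cc1ccc(O[Si](C(C)C)(C(C)C)C(C)C)c(OC)c1)CO | intermediate
18 | (2R,3R)-2-[(4-hydroxy-3-methoxyphenyl)methyl]-3-{[3-methoxy-4-(triisopropylsilyloxy)phenyl]methyl}butane-1,4-diol (mono-silyl ether of (−)-secoisolariciresinol) | COc1cc(C[C@@H](CO)[C@@H](Cc2ccc(O)c(OC)c2)CO)ccc1O[Si](C(C)C)(C(C)C)C(C)C | intermediate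
19 | para-quinone methide of 18 (ring B as 2-methoxy-4-alkylidenecyclohexa-2,5-dien-1-one, exocyclic C=C at C2; C3 and C4 as in 18) | COC1=CC(=C[C@@H](CO)[C@H](CO)Cc2ccc(O[Si](C(C)C)(C(C)C)C(C)C)c(OC)c2)C=CC1=O | intermediate
20 | [(2S,3R,4R)-2-(4-hydroxy-3-methoxyphenyl)-4-{[3-methoxy-4-(triisopropylsilyloxy)phenyl]methyl}oxolan-3-yl]methanol | COc1cc(C[C@H]2CO[C@H](c3ccc(O)c(OC)c3)[C@H]2CO)ccc1O[Si](C(C)C)(C(C)C)C(C)C | intermediate
21 | 3-methylbutanoyl chloride | CC(C)CC(=O)Cl | starting material
22 | {(2S,3R,4R)-2-[3-methoxy-4-(3-methylbutanoyloxy)phenyl]-4-{[3-methoxy-4-(triisopropylsilyloxy)phenyl]methyl}oxolan-3-yl}methyl 3-methylbutanoate | COc1cc(C[C@H]2CO[C@H](c3ccc(OC(=O)CC(C)C)c(OC)c3)[C@H]2COC(=O)CC(C)C)ccc1O[Si](C(C)C)(C(C)C)C(C)C | intermediate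
23 | [(2S,3R,4R)-2-(4-hydroxy-3-methoxyphenyl)-4-{[3-methoxy-4-(triisopropylsilyloxy)phenyl]methyl}oxolan-3-yl]methyl 3-methylbutanoate | COc1cc(C[C@H]2CO[C@H](c3ccc(O)c(OC)c3)[C@H]2COC(=O)CC(C)C)ccc1O[Si](C(C)C)(C(C)C)C(C)C | intermediate
24 | (+)-9'-isovaleroxylariciresinol | COc1cc(C[C@H]2CO[C@H](c3ccc(O)c(OC)c3)[C@H]2COC(=O)CC(C)C)ccc1O | target

**Step count**

Total steps: 12. Longest linear sequence: 11 (steps 1–4 and 6–12; step 5 is a one-step side branch).

**Steps most likely to fail, with fallbacks**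

Step 9. The cyclised product carries a C2–H that is again benzylic, para to the free hydroxyl and now also next to the ring oxygen, so a second hydride abstraction with ring cleavage may compete. Carbon attack of ring A on the quinone methide (six-membered Friedel–Crafts closure), tautomerisation of the quinone methide to a styrene, and insufficient facial selectivity at C2 are further ways the step may go astray. The fallback brings in the C2 oxygen as a carbinol and does not rely on C–H oxidation. It sets out from lactone 12. Aldol addition of its lithium enolate (LiN(SiMe3)2, THF, −78 °C) to commercial 4-(benzyloxy)-3-methoxybenzaldehyde should give, anti to the C4 substituent, (3S,4R)-3-{[4-(benzyloxy)-3-methoxyphenyl](hydroxy)methyl}-4-{[3-methoxy-4-(triisopropylsilyloxy)phenyl]methyl}oxolan-2-one F1 as a mixture of carbinol epimers. LiAlH4 (THF, 0 °C) should reduce it to (2R,3R)-2-{[4-(benzyloxy)-3-methoxyphenyl](hydroxy)methyl}-3-{[3-methoxy-4-(triisopropylsilyloxy)phenyl]methyl}butane-1,4-diol F2. Catalytic 10-camphorsulfonic acid in CH2Cl2 at 0 °C ionises the benzylic alcohol of either epimer to the para-alkoxybenzyl cation, which the C5 hydroxyl captures in a 5-exo closure to the 2,3-trans oxolane [(2S,3R,4R)-2-[4-(benzyloxy)-3-methoxyphenyl]-4-{[3-methoxy-4-(triisopropylsilyloxy)phenyl]methyl}oxolan-3-yl]methanol F3. Hydrogenolysis (H2, 10% Pd/C, EtOAc, stopped after one equivalent of hydrogen) removes the benzyl ether and the route is rejoined at compound 20.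

Step 4. The lithium alkoxide formed in the reduction may lactonise in the reducing medium and be reduced further to a diol, or hydride may attack the ring carbonyl of the auxiliary and open it. The fallback separates cleavage of the auxiliary from reduction. It sets out from imide 10. Hydrolysis with LiOH and H2O2 (THF–H2O, 0 °C) should give (2R)-4-tert-butoxy-2-{[3-methoxy-4-(triisopropylsilyloxy)phenyl]methyl}-4-oxobutanoic acid F4. BH3·SMe2 (THF, 0 °C) reduces the free carboxylic acid in preference to the tert-butyl ester, and the route is rejoined at hydroxy ester 11, which is lactonised to 12 with the acid treatment of step 4.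

Step 11. Discrimination between the aryl and the alkyl ester may be incomplete, with slow loss of the C9' ester on longer exposure to the amine. The fallback avoids over-acylation altogether. It sets out from compound 20. A Mitsunobu esterification (PPh3, diisopropyl azodicarboxylate, 3-methylbutanoic acid, THF, 0 °C) activates only the primary alcohol as its alkoxyphosphonium ion, and the carboxylate, far more acidic than the phenol, acts as the nucleophile. This should give compound 23 directly, where the route is rejoined; no new compound is made (F0).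

**Further compounds**

F1 | step 9 | (3S,4R)-3-{[4-(benzyloxy)-3-methoxyphenyl](hydroxy)methyl}-4-{[3-methoxy-4-(triisopropylsilyloxy)phenyl]methyl}oxolan-2-one | O=C1[C@H](C(O)c2ccc(OCc3ccccc3)c(OC)c2)[C@@H](Cc2ccc(O[Si](C(C)C)(C(C)C)C(C)C)c(OC)c2)CO1
F2 | step 9 | (2R,3R)-2-{[4-(benzyloxy)-3-methoxyphenyl](hydroxy)methyl}-3-{[3-methoxy-4-(triisopropylsilyloxy)phenyl]methyl}butane-1,4-diol | OC[C@H](C(O)c1ccc(OCc2ccccc2)c(OC)c1)[C@@H](Cc1ccc(O[Si](C(C)C)(C(C)C)C(C)C)c(OC)c1)CO
F3 | step 9 | [(2S,3R,4R)-2-[4-(benzyloxy)-3-methoxyphenyl]-4-{[3-methoxy-4-(triisopropylsilyloxy)phenyl]methyl}oxolan-3-yl]methanol | COc1cc(C[C@H]2CO[C@H](c3ccc(OCc4ccccc4)c(OC)c3)[C@H]2CO)ccc1O[Si](C(C)C)(C(C)C)C(C)C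
F4 | step 4 | (2R)-4-tert-butoxy-2-{[3-methoxy-4-(triisopropylsilyloxy)phenyl]methyl}-4-oxobutanoic acid | CC(C)(C)OC(=O)C[C@@H](Cc1ccc(O[Si](C(C)C)(C(C)C)C(C)C)c(OC)c1)C(=O)O
F0 | step 11 | none | none
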